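Readings and results are calculated with made-up constants.

The vessel is closed, stirred and isothermal. Solid J dissolves into L, and L passes on to the other species.

| flask | J | remark | time |
|---|---|---|---|
| grey | 0.044 M | run made earlier |  |
| red | 0.18 M | run made earlier |  |
| flask | 0.089 M |  | 15 d |

| run | time / d | J / % | Q / % |
|---|---|---|---|
| grey | 1.25 | 0 | 90.0 |
| grey | 2.08 | 0 | 96.5 |
| grey | 3.00 | 0.3 | 96.8 |
| grey | 5.00 | 0 | 95.7 |
| grey | 10.0 | 0 | 96.6 |
| grey | 15.0 | 0 | 96.9 |
| red | 1.25 | 59.9 | 28.9 |
| red | 2.08 | 34.8 | 54.6 |
| red | 3.00 | 7.5 | 80.3 |
| red | 5.00 | 0 | 96.1 |
| red | 10.0 | 0 | 96.3 |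
| red | 15.0 | 0 | 97.2 |

(scatter of a reading: 0.5 percentage points)

- J is a solid; its amount is given per volume of the solution
- on the list of suspects stand: L <-> E; L <-> Q; E <-> Q; E -> X; J <-> L
- at the start none of J is in solution
- what has only dissolved of J counts as not reacted
- the reaction counts as stopped when no species that holds the J changes by six tenths of a point or more over the second half of the time
- L means what is dissolved; the solid is not counted in it

1. why nothing more happens at 15 d, or that something still does (for what has run out or reacted, a solid counts together with what of it has only dissolved) (forward and back rates have come level / all of J has reacted / it is still moving)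
2. part of the J that has turned into other species by 15 d (what has only dissolved does not count)
3. amount of Q at 15 d, in percent of the J charged
4. amount of L at 15 d, in percent of the J charged

My own reckoning replaces the curved fall of solid in the red run by its mean. From the charge to 3.00 d, that run lost solid at 0.0555 M d⁻¹ on average, which treats dissolution as pseudo-zero-order. Dividing this flask's charge by that rate gives 1.60 d, and charge over mean rate is the clearing time. The error is small: the red run's stretch up to 1.25 d gives 0.0577 M d⁻¹ and its later stretch 0.0539 M d⁻¹, so the clearing time lies between 1.54 d and 1.65 d. The grey run agrees, with a clearing time of 0.793 d and J reading 0% at 1.25 d. Since the clearing time is shorter than the flask's 15 d, the dispute is over the end state.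

Two chemists read the final gap beneath Q, 3.10% in the grey run and 2.80% in the red. The first holds that L, E and Q stand in first-order equilibrium, so a gap that barely moves with the charge is L and E. The second holds that E and Q form side by side, so the gap is by-product and all of J has reacted. Neither L nor E was measured.

The forecast takes the first side: “I lean towards equilibrium, which is a judgement call”. It gives forward and back rates have come level, conversion 98.5%, Q 96.6% and L 1.5%.

The simulation gives forward and back rates have come level, conversion 97.6%, Q 96.8% and L 2.36%, with X at 0.00963%. The side-by-side fit gives a conversion of >99.9%.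

    L ⇌ E (K = 0.330, k = 0.280 h⁻¹)
    L ⇌ Q (K = 41.0, k = 0.150 h⁻¹)
    E ⇌ Q (k = 0.0580 h⁻¹)
    E → X (k = 2.20 × 10⁻⁵ h⁻¹)
    J ⇌ L, rate k5*(cs5 - [L]) while solid is left; crystals form when [L] > cs5 (solubility = 0.0760 M, k = 0.0370 h⁻¹)

This flask's solid read 3.83% at 1.50 d, close to clearing at the reckoned 1.60 d, and the neighbour flask with 0.053 M of J, clearing time 0.955 d, shows J 0% and Q 96.8% at 15.0 d. In this flask the relaxation half-life of E and Q, 0.494 d, is shorter than 15 d, whereas the half-life of E by its turning into X alone, 1300 d, is longer; that span is the first chemist's region, and at 150 d this flask holds L at 2.36% and E at 0.779% against X at 0.0652%.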